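# Synthesis proposal for the target (31)

## Analysis of the target

The target (31) is a cardamonin-type chalcone (2',4'-dihydroxy-6'-methoxy) whose ring A carries at C3' a linear 1,7-diarylheptanoid bound through its C1. C1 (R) is a methine that joins ring A, the 4-hydroxyphenyl ring (ring B) and the (E)-C2=C3 alkene; C5 (S) is a secondary carbinol. The two stereocentres are 1,5-related across the alkene, so neither can control the other. Each must be set by its own reagent, and any shortfall in enantiomeric purity would appear as diastereomers that are hard to separate. The sensitive groups are the 2'-hydroxychalcone (flavanone closure under acid or base, Michael acceptor), the free phenols on an oxidisable phloroglucinol-type ring, and the C1–H bond, which is doubly benzylic and allylic. Base at C1–H or metal-hydride migration of the alkene into conjugation would erase C1. The main difficulty is ring A: five substituents in the fixed order acyl (C1'), OH (C2'), side chain (C3'), OH (C4'), H (C5'), OMe (C6'). The bulky chiral methine sits between two oxygens, and only one of three oxygens is methylated. Friedel–Crafts alkylation of a phloroglucinol ether would control neither the position nor C1. The strategy rests on reading ring A before acylation as a 2-alkyl-5-methoxyresorcinol. C3' and C4' (alkyl, oxygen) are the two carbons of a siloxyalkyne. C2', C1', C6' and C5' (O, H, OMe, H) are the four carbons of a 3-methoxy vinylketene, so the ring can be built around the side chain that is already in place.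

## Retrosynthetic reasoning

**Protecting groups and the chalcone carbonyl.** Target 31 is traced to its fully protected form 30 (three MOM ethers, one TBS ether), so that the last step is one mild acidic operation. The C1'–C(=O) bond is then cut. Ketone 30 comes from carbinol 29 by oxidation of a benzylic, allylic alcohol, and 29 from aryllithium 28 and cinnamaldehyde 27. Cutting here avoids Friedel–Crafts acylation, whose strong acid threatens the C3'–C1 bond and the alkene. It also places the acyl group exactly where a halogen sits in iodide 26.

**C2=C3 alkene.** Iodide 26 is opened at the alkene by cross-metathesis into the terminal olefin 22 and the homoallylic silyl ether 25. This makes the route convergent and takes C5 out of the main line. Alcohol 24 (silylated to 25) comes from aldehyde 23 by catalytic asymmetric allylation. The forward reaction must give the E-alkene without moving the double bond into conjugation with the two rings at C1.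

**Ring A substituents.** Iodide 22 derives from the bis-MOM ether 21, and 21 from resorcinol 20, which is the desilylated form of phenol 19. The detour through 20 is deliberate. With both ring A oxygens carrying the same group, the ring is symmetric about the C3'–C6' axis. The two free positions are then equivalent, so iodination and the later acylation have only one outcome.

**Ring A itself (key disconnection).** Phenol 19 is cut at C2'–C3' and C4'–C5', with C1'–C2' as the ring-closing bond. This gives siloxyalkyne 14 and 3-methoxycyclobutenone 2, the latent form of vinylketene 15. All ring A substituents are fixed by the two partners, and the chiral side chain is placed between the two oxygens by the polarity of the alkyne, not by a substitution on an existing arene. The forward cascade is neutral, which suits the acid- and base-sensitive C1.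

**Ynol ether.** Siloxyalkyne 14 comes from terminal alkyne 11 by oxidation of its acetylide 12 with a peroxide to ynolate 13 and O-silylation. Alkyne 11 comes from silylalkyne 10 by protodesilylation. No carbon–carbon bond is made here, so the stereocentre of 10 is carried over.

**C1 stereocentre.** Enyne 10 is cut between C1 and the alkyne into the racemic aryl vinyl carbinol 9 and alkynyltrifluoroborate 6. An iridium-catalysed enantioconvergent allylic alkynylation forms this bond, sets C1 and leaves the terminal vinyl group needed for the metathesis. Carbinol 9 comes from aldehyde 8 (vinyl addition), 8 from 7 by protection, and 6 from alkyne 3.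

**Cyclobutenone.** Compound 2 is reached from the commercial ethyl vinylogous ester 1 by alkoxy exchange, which puts the C6' methyl ether in place before the ring exists.

## Alternatives that were turned down

**Alternative 1: three-component carbonylative coupling at the chalcone carbonyl.** The disconnection removes both bonds at the carbonyl. A palladium-catalysed carbonylative Suzuki coupling would join the ring A iodide A1 (the constitution of 26), (E)-styrylboronic acid A2 and carbon monoxide A3 to give the protected chalcone A4; no ring is formed.
- For: it reaches the ketone oxidation state in one step. It needs no organolithium near the acidic C1–H and no separate oxidation, and is one step shorter than the exchange, addition and oxidation sequence used here. On that point it is stronger.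
- Against: A1 is electron-rich and flanked by two ortho oxygens, so oxidative addition and carbon monoxide insertion are slow. Direct coupling without insertion and further reaction of the enone product are plausible losses.
- Comparison: this step only decorates a ring A that already carries the side chain between its oxygens, so the central problem is left unsolved. The chosen strategy solves that problem in its key step. The coupling is kept as the fallback for step 15.

**Alternative 2: Claisen-type folding of an open-chain tetraketide.** Ring A would be closed at C1'–C6'. In the masked polyketone A5 a magnesium alkoxide base would enolise the methylene next to the cinnamoyl ketone; this carbon would add to the terminal ketene-acetal carbon and, after loss of alkoxide, give A6 with ring A complete as its methyl ether.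
- For: it follows the biosynthesis and delivers the acyl group, both free ring A hydroxyls and the methyl ether at once. The iodination, metalation, oxidation and ring A protection steps of the chosen route would not be needed. In the endgame it is clearly shorter.
- Against: A5 is a 1,3,5-triketone with several enolisable sites, an enone acceptor and a ketene acetal. Pyranone formation, aldol closure onto a ketone and conjugate additions compete with the desired C-acylation-type closure. Assembling A5 with the C1 stereocentre on its central carbon is a long linear task through labile intermediates.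
- Comparison: the chosen benzannulation uses two stable partners and a pericyclic cascade whose regiochemistry is fixed by polarity. The price is a longer but conventional endgame.

**Alternative 3: conjunctive coupling for C3–C6.** The C3–C4 and C5–C6 bonds would be formed together. The ate complex from vinylboronic pinacol ester A8 and phenethyllithium A9 would react with the (E)-alkenyl bromide A7 under a chiral bisphosphine–palladium catalyst to give the C5 boronate A10.
- For: C5 is set by the catalyst in the bond-forming step and oxidation of the carbon–boron bond is stereoretentive. Ruthenium-hydride migration of the alkene cannot occur and no tin reagent is needed. On control of alkene position it is at least as good as metathesis.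
- Against: A7 already contains ring A with the C1 stereocentre, so the hardest bond construction is presupposed. Making the E-bromide from the terminal vinyl group costs extra steps. The strongly basic ate-complex chemistry meets the acidic C1–H of A7, and oxidation of A10 and the whole chalcone installation still follow.
- Comparison: the chosen route obtains C5 from a simple carbonyl allylation of a cheap aldehyde. It forms the E-alkene in one step from the vinyl group that the alkynylation leaves behind.

Key step: step 8

Assumption on the chemistry: the (R)-configured phosphoramidite–olefin ligand is taken to deliver the alkynyl group to the face of the iridium allyl complex that gives (R)-10. If the sense of induction is the opposite, the (S)-ligand is used and nothing else changes.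

## Route

Step 1
Reactants: 1 3-ethoxycyclobut-2-en-1-one
Product: 2 3-methoxycyclobut-2-en-1-one
Conditions: MeOH (solvent), camphorsulfonic acid (2 mol%), 4 Å MS, rt; NaHCO3; concentrate, repeat once; bulb-to-bulb distillation
Reagents that add atoms: methanol, CO
Why: Acid-catalysed transetherification of a vinylogous ester: methanol adds at C3 of the protonated enone and ethanol leaves; the large excess of methanol drives the exchange and dry conditions prevent hydrolysis to the 1,3-dione.

Step 2
Reactants: 3 ethynyltrimethylsilane
Product: 6 potassium trifluoro[(trimethylsilyl)ethynyl]borate, via lithium (trimethylsilyl)acetylide 4 (not isolated), via lithium trimethoxy(alkynyl)borate 5 (not isolated)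
Conditions: n-BuLi, THF, −78 °C; B(OMe)3, −78 → −20 °C; aq KHF2, −20 °C → rt
Reagents that add atoms: trimethyl borate, COB(OC)OC; potassium hydrogen difluoride, [K+].[F-].F
Why: Standard preparation of a potassium alkynyltrifluoroborate by deprotonation, borylation and fluoride exchange; the acidic bifluoride converts the ate complex to the air-stable salt and should leave the carbon–silicon bond intact.

Step 3
Reactants: 7 4-hydroxybenzaldehyde
Product: 8 4-(methoxymethoxy)benzaldehyde
Conditions: MOMCl, i-Pr2NEt, CH2Cl2, 0 °C → rt
Reagents that add atoms: chloromethyl methyl ether, COCCl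
Why: O-alkylation of the phenol; the MOM ether tolerates Grignard, lithium amide and fluoride reagents and is removed with the other acetals at the end.

Step 4
Reactants: 8 4-(methoxymethoxy)benzaldehyde
Product: 9 rac-1-[4-(methoxymethoxy)phenyl]prop-2-en-1-ol
Conditions: CH2=CHMgBr, THF, −78 → 0 °C; aq NH4Cl
Reagents that add atoms: vinylmagnesium bromide, C=C[Mg]Br
Why: Grignard 1,2-addition to an aryl aldehyde; the racemate is wanted because the next step is enantioconvergent.

Step 5
Reactants: 9 rac-1-[4-(methoxymethoxy)phenyl]prop-2-en-1-ol; 6 potassium trifluoro[(trimethylsilyl)ethynyl]borate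
Product: 10 (R)-{3-[4-(methoxymethoxy)phenyl]pent-4-en-1-yn-1-yl}trimethylsilane
Conditions: [Ir(cod)Cl]2 (4 mol%), (R)-BINOL-derived dibenzo[b,f]azepin-5-yl phosphoramidite (16 mol%), KHF2, CF3CO2H, n-Bu4NBr (cat.), 1,4-dioxane, rt
Reagents that add atoms: none
Why: Iridium-catalysed enantioconvergent allylic alkynylation of a branched aryl vinyl carbinol: acid-promoted ionisation of either enantiomer of 9 gives the same iridium allyl complex, the alkynyl group is transferred from boron to the benzylic terminus (branched product), and the chiral phosphoramidite–olefin ligand selects the face, which sets C1.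

Step 6
Reactants: 10 (R)-{3-[4-(methoxymethoxy)phenyl]pent-4-en-1-yn-1-yl}trimethylsilane
Product: 11 (S)-1-(methoxymethoxy)-4-(pent-1-en-4-yn-3-yl)benzene
Conditions: K2CO3 (0.2 equiv), MeOH, 0 °C
Reagents that add atoms: none
Why: Methoxide-mediated protodesilylation of an alkynylsilane, run cold and with substoichiometric base to keep the skipped enyne from isomerising; the arrangement at the stereocentre is unchanged and the descriptor becomes S only because aryl outranks ethynyl.

Step 7
Reactants: 11 (S)-1-(methoxymethoxy)-4-(pent-1-en-4-yn-3-yl)benzene
Product: 14 (R)-triisopropyl({3-[4-(methoxymethoxy)phenyl]pent-4-en-1-yn-1-yl}oxy)silane, via lithium acetylide 12 (not isolated), via lithium ynolate 13 (not isolated)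
Conditions: LiN(SiMe3)2 (1.0 equiv), THF, −78 °C; LiOOt-Bu [from t-BuOOH + LiN(SiMe3)2, THF, −78 °C], −78 → 0 °C; i-Pr3SiOTf, −78 → 0 °C; filtration through basic alumina
Reagents that add atoms: tert-butyl hydroperoxide, CC(C)(C)OO; triisopropylsilyl trifluoromethanesulfonate, CC(C)[Si](OS(=O)(=O)C(F)(F)F)(C(C)C)C(C)C
Why: Oxidation of a lithium acetylide with lithium tert-butyl peroxide (attack of the acetylide on the peroxide oxygen) gives the ynolate, which the bulky silyl triflate traps on oxygen; the amide base is too weak to remove C3–H, and once the alkyne is deprotonated the negative charge of 12 and 13 shields that position.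

Step 8
Reactants: 14 (R)-triisopropyl({3-[4-(methoxymethoxy)phenyl]pent-4-en-1-yn-1-yl}oxy)silane; 2 3-methoxycyclobut-2-en-1-one
Product: 19 5-methoxy-2-{(R)-1-[4-(methoxymethoxy)phenyl]allyl}-3-[(triisopropylsilyl)oxy]phenol, via 3-methoxy vinylketene 15 (not isolated), via cyclobutenone adduct 16 (not isolated), via dienylketene 17 (not isolated), via cyclohexa-2,4-dienone 18 (not isolated)
Conditions: 2 (1.5 equiv, two portions), toluene, 110 °C, sealed tube, dark
Reagents that add atoms: none
Why: On heating, 2 undergoes a four-electron conrotatory ring opening to vinylketene 15, whose electrophilic carbonyl carbon is attacked by the nucleophilic, side-chain-bearing carbon of the polarised siloxyalkyne 14 in a [2+2] cycloaddition, so that C2'–C3' forms from the ketene carbon and C4'–C5' from the ketene alpha carbon, giving 16. A second four-electron opening of 16, which is reversible so that the isomer with the methoxyvinyl group turned towards the ketene is drained off, gives dienylketene 17; this closes ring A by a thermal disrotatory six-electron electrocyclisation between the ketene carbon and the terminal methylene (bond C1'–C2', six-membered carbocycle 18), and enolisation gives phenol 19. The closest known reaction type is the Danheiser benzannulation of cyclobutenones with trialkylsiloxyalkynes to resorcinol monosilyl ethers; the 3-alkoxy group on the cyclobutenone is the unusual element and is the reason for a temperature above the usual 80 °C. No new stereocentre remains in 19, since C4 of 16 is lost on ring opening, and the C1 stereocentre from step 5 is carried through because the cascade is neutral and no intermediate makes C1–H more acidic. The step needs regioselectivity in the [2+2] addition, which the donor oxygen of 14 secures by making the carbon that bears the side chain the nucleophilic terminus, and chemoselectivity for the triple bond over the vinyl group, which follows from the far higher reactivity of an electron-rich alkyne towards ketenes. The bulky triisopropylsilyl group keeps silicon on oxygen during heating and marks the C4' oxygen until the ring is complete.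

Step 9
Reactants: 19 5-methoxy-2-{(R)-1-[4-(methoxymethoxy)phenyl]allyl}-3-[(triisopropylsilyl)oxy]phenol
Product: 20 5-methoxy-2-{(R)-1-[4-(methoxymethoxy)phenyl]allyl}benzene-1,3-diol
Conditions: n-Bu4NF (1.1 equiv), THF, 0 °C; aq NH4Cl; used directly under argon
Reagents that add atoms: none
Why: Fluoride cleavage of an aryl silyl ether (phenoxide as leaving group); the resorcinol is symmetric about the C3'–C6' axis, which removes the difference between the two open ring positions.

Step 10
Reactants: 20 5-methoxy-2-{(R)-1-[4-(methoxymethoxy)phenyl]allyl}benzene-1,3-diol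
Product: 21 5-methoxy-1,3-bis(methoxymethoxy)-2-{(R)-1-[4-(methoxymethoxy)phenyl]allyl}benzene
Conditions: MOMCl (3 equiv), i-Pr2NEt, n-Bu4NI (cat.), CH2Cl2, 0 → 40 °C
Reagents that add atoms: chloromethyl methyl ether, COCCl
Why: Double O-alkylation of the hindered phenols with a hard electrophile under amine base, which favours O- over C-alkylation and does not touch C1–H; the MOM ethers later stabilise the ortho-aryllithium.

Step 11
Reactants: 21 5-methoxy-1,3-bis(methoxymethoxy)-2-{(R)-1-[4-(methoxymethoxy)phenyl]allyl}benzene
Product: 22 2-iodo-1-methoxy-3,5-bis(methoxymethoxy)-4-{(R)-1-[4-(methoxymethoxy)phenyl]allyl}benzene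
Conditions: NIS (1.0 equiv), MeCN, 0 °C, dark
Reagents that add atoms: N-iodosuccinimide, O=C1CCC(=O)N1I
Why: Electrophilic aromatic iodination of a trialkoxybenzene, which needs no acid; the two open positions of ring A are equivalent, ring B and the terminal alkene are far less nucleophilic, and one equivalent of reagent limits double iodination.

Step 12
Reactants: 23 3-phenylpropanal
Product: 24 (S)-1-phenylhex-5-en-3-ol
Conditions: (R)-BINOL (10 mol%), Ti(Oi-Pr)4 (10 mol%), 4 Å MS, allylSnBu3, CH2Cl2, −20 °C; aq NaHCO3
Reagents that add atoms: allyltributylstannane, C=CC[Sn](CCCC)(CCCC)CCCC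
Why: Keck asymmetric allylation: the BINOL–titanium Lewis acid activates the aldehyde and directs the allylstannane to its re face, which sets C5 as S.

Step 13
Reactants: 24 (S)-1-phenylhex-5-en-3-ol
Product: 25 (S)-tert-butyldimethyl[(1-phenylhex-5-en-3-yl)oxy]silane
Conditions: TBSCl, imidazole, DMF, rt
Reagents that add atoms: tert-butyldimethylsilyl chloride, CC(C)(C)[Si](C)(C)Cl
Why: Silylation of a secondary alcohol; the ether survives metathesis, organolithium and MnO2 and falls off under the same mild acid as the MOM groups.

Step 14
Reactants: 22 2-iodo-1-methoxy-3,5-bis(methoxymethoxy)-4-{(R)-1-[4-(methoxymethoxy)phenyl]allyl}benzene; 25 (S)-tert-butyldimethyl[(1-phenylhex-5-en-3-yl)oxy]silane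
Product: 26 tert-butyl({(3S,5E,7R)-7-[3-iodo-4-methoxy-2,6-bis(methoxymethoxy)phenyl]-7-[4-(methoxymethoxy)phenyl]-1-phenylhept-5-en-3-yl}oxy)dimethylsilane
Conditions: second-generation Grubbs catalyst RuCl2(=CHPh)(H2IMes)(PCy3) (5–10 mol%), 25 (3 equiv), 1,4-benzoquinone (10 mol%), CH2Cl2, 40 °C
Reagents that add atoms: none
Why: Olefin cross-metathesis between a hindered terminal olefin that does not homodimerise (22) and an unhindered one used in excess (25); the E-alkene is the thermodynamic product and benzoquinone intercepts ruthenium hydrides that would move the double bond into conjugation at C1.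

Step 15
Reactants: 26 tert-butyl({(3S,5E,7R)-7-[3-iodo-4-methoxy-2,6-bis(methoxymethoxy)phenyl]-7-[4-(methoxymethoxy)phenyl]-1-phenylhept-5-en-3-yl}oxy)dimethylsilane; 27 (E)-cinnamaldehyde
Product: 29 (2E)-1-{3-[(1R,2E,5S)-5-[(tert-butyldimethylsilyl)oxy]-1-[4-(methoxymethoxy)phenyl]-7-phenylhept-2-en-1-yl]-6-methoxy-2,4-bis(methoxymethoxy)phenyl}-3-phenylprop-2-en-1-ol (both carbinol epimers), via ring A aryllithium 28 (not isolated)
Conditions: n-BuLi (1.05 equiv), THF, −78 °C, 5 min; then 27 (1.5 equiv), −78 °C; aq NH4Cl
Reagents that add atoms: none
Why: Lithium–iodine exchange is far faster than deprotonation at −78 °C and gives an aryllithium held by the flanking OMOM and OMe groups, which adds 1,2 to the enal; the new carbinol centre is not controlled and is removed in the next step.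

Step 16
Reactants: 29 (2E)-1-{3-[(1R,2E,5S)-5-[(tert-butyldimethylsilyl)oxy]-1-[4-(methoxymethoxy)phenyl]-7-phenylhept-2-en-1-yl]-6-methoxy-2,4-bis(methoxymethoxy)phenyl}-3-phenylprop-2-en-1-ol
Product: 30 (2E)-1-{3-[(1R,2E,5S)-5-[(tert-butyldimethylsilyl)oxy]-1-[4-(methoxymethoxy)phenyl]-7-phenylhept-2-en-1-yl]-6-methoxy-2,4-bis(methoxymethoxy)phenyl}-3-phenylprop-2-en-1-one
Conditions: MnO2 (activated, excess), CH2Cl2, rt
Reagents that add atoms: none
Why: MnO2 oxidises only the doubly activated (benzylic and cinnamylic) alcohol under neutral conditions, so the silyl ether, the acetals and C1–H are left alone.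

Step 17
Reactants: 30 (2E)-1-{3-[(1R,2E,5S)-5-[(tert-butyldimethylsilyl)oxy]-1-[4-(methoxymethoxy)phenyl]-7-phenylhept-2-en-1-yl]-6-methoxy-2,4-bis(methoxymethoxy)phenyl}-3-phenylprop-2-en-1-one
Product: 31 (2E)-1-{2,4-dihydroxy-3-[(1R,2E,5S)-5-hydroxy-1-(4-hydroxyphenyl)-7-phenylhept-2-en-1-yl]-6-methoxyphenyl}-3-phenylprop-2-en-1-one
Conditions: HCl (aq, ca. 2 M final concentration) in MeOH, rt
Reagents that add atoms: none
Why: Acid-catalysed acetal exchange with methanol removes the three MOM groups and the TBS ether in one operation; dilute acid at room temperature is chosen so that the 2'-hydroxychalcone is not driven to the flavanone, and the acyl group now deactivates ring A against ipso-protonation.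

## Compound list

1 | 3-ethoxycyclobut-2-en-1-one | CCOC1=CC(=O)C1 | starting material
2 | 3-methoxycyclobut-2-en-1-one | COC1=CC(=O)C1 | intermediate
3 | ethynyltrimethylsilane | C#C[Si](C)(C)C | starting material
4 | lithium (trimethylsilyl)acetylide | [Li]C#C[Si](C)(C)C | intermediate (not isolated)
5 | lithium trimethoxy[(trimethylsilyl)ethynyl]borate | [Li+].CO[B-](OC)(OC)C#C[Si](C)(C)C | intermediate (not isolated)
6 | potassium trifluoro[(trimethylsilyl)ethynyl]borate | [K+].F[B-](F)(F)C#C[Si](C)(C)C | intermediate
7 | 4-hydroxybenzaldehyde | O=Cc1ccc(O)cc1 | starting material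
8 | 4-(methoxymethoxy)benzaldehyde | COCOc1ccc(C=O)cc1 | intermediate
9 | rac-1-[4-(methoxymethoxy)phenyl]prop-2-en-1-ol | COCOc1ccc(C(O)C=C)cc1 | intermediate
10 | (R)-{3-[4-(methoxymethoxy)phenyl]pent-4-en-1-yn-1-yl}trimethylsilane | C[Si](C)(C)C#C[C@H](C=C)c1ccc(OCOC)cc1 | intermediate
11 | (S)-1-(methoxymethoxy)-4-(pent-1-en-4-yn-3-yl)benzene | C#C[C@H](C=C)c1ccc(OCOC)cc1 | intermediate
12 | lithium acetylide of 11 | [Li]C#C[C@H](C=C)c1ccc(OCOC)cc1 | intermediate (not isolated)
13 | lithium (R)-3-[4-(methoxymethoxy)phenyl]pent-4-en-1-yn-1-olate | [Li]OC#C[C@H](C=C)c1ccc(OCOC)cc1 | intermediate (not isolated)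
14 | (R)-triisopropyl({3-[4-(methoxymethoxy)phenyl]pent-4-en-1-yn-1-yl}oxy)silane | CC(C)[Si](C(C)C)(C(C)C)OC#C[C@H](C=C)c1ccc(OCOC)cc1 | intermediate
15 | 3-methoxybuta-1,3-dien-1-one | C=C(OC)C=C=O | intermediate (not isolated)
16 | 4-(1-methoxyvinyl)-2-{(R)-1-[4-(methoxymethoxy)phenyl]allyl}-3-[(triisopropylsilyl)oxy]cyclobut-2-en-1-one (both C4 epimers) | O=C1C([C@H](C=C)c2ccc(OCOC)cc2)=C(O[Si](C(C)C)(C(C)C)C(C)C)C1C(OC)=C | intermediate (not isolated)
17 | (3E)-5-methoxy-2-{(R)-1-[4-(methoxymethoxy)phenyl]allyl}-3-[(triisopropylsilyl)oxy]hexa-1,3,5-trien-1-one | O=C=C([C@H](C=C)c1ccc(OCOC)cc1)/C(O[Si](C(C)C)(C(C)C)C(C)C)=C\C(OC)=C | intermediate (not isolated)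
18 | 5-methoxy-2-{(R)-1-[4-(methoxymethoxy)phenyl]allyl}-3-[(triisopropylsilyl)oxy]cyclohexa-2,4-dien-1-one | O=C1CC(OC)=CC(O[Si](C(C)C)(C(C)C)C(C)C)=C1[C@H](C=C)c2ccc(OCOC)cc2 | intermediate (not isolated)
19 | 5-methoxy-2-{(R)-1-[4-(methoxymethoxy)phenyl]allyl}-3-[(triisopropylsilyl)oxy]phenol | COc1cc(O)c([C@H](C=C)c2ccc(OCOC)cc2)c(O[Si](C(C)C)(C(C)C)C(C)C)c1 | intermediate
20 | 5-methoxy-2-{(R)-1-[4-(methoxymethoxy)phenyl]allyl}benzene-1,3-diol | COc1cc(O)c([C@H](C=C)c2ccc(OCOC)cc2)c(O)c1 | intermediate
21 | 5-methoxy-1,3-bis(methoxymethoxy)-2-{(R)-1-[4-(methoxymethoxy)phenyl]allyl}benzene | COc1cc(OCOC)c([C@H](C=C)c2ccc(OCOC)cc2)c(OCOC)c1 | intermediate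
22 | 2-iodo-1-methoxy-3,5-bis(methoxymethoxy)-4-{(R)-1-[4-(methoxymethoxy)phenyl]allyl}benzene | COc1cc(OCOC)c([C@H](C=C)c2ccc(OCOC)cc2)c(OCOC)c1I | intermediate
23 | 3-phenylpropanal | O=CCCc1ccccc1 | starting material
24 | (S)-1-phenylhex-5-en-3-ol | C=CC[C@@H](O)CCc1ccccc1 | intermediate
25 | (S)-tert-butyldimethyl[(1-phenylhex-5-en-3-yl)oxy]silane | C=CC[C@@H](O[Si](C)(C)C(C)(C)C)CCc1ccccc1 | intermediate
26 | tert-butyl({(3S,5E,7R)-7-[3-iodo-4-methoxy-2,6-bis(methoxymethoxy)phenyl]-7-[4-(methoxymethoxy)phenyl]-1-phenylhept-5-en-3-yl}oxy)dimethylsilane | COc1cc(OCOC)c([C@H](/C=C/C[C@@H](O[Si](C)(C)C(C)(C)C)CCc2ccccc2)c2ccc(OCOC)cc2)c(OCOC)c1I | intermediate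
27 | (E)-cinnamaldehyde | O=C/C=C/c1ccccc1 | starting material
28 | ring A aryllithium from 26 (lithium in place of iodine) | COc1cc(OCOC)c([C@H](/C=C/C[C@@H](O[Si](C)(C)C(C)(C)C)CCc2ccccc2)c2ccc(OCOC)cc2)c(OCOC)c1[Li] | intermediate (not isolated)
29 | protected chalcone carbinol (both carbinol epimers), name as in step 15 | COc1cc(OCOC)c([C@H](/C=C/C[C@@H](O[Si](C)(C)C(C)(C)C)CCc2ccccc2)c2ccc(OCOC)cc2)c(OCOC)c1C(O)/C=C/c1ccccc1 | intermediate
30 | fully protected target, name as in step 16 | COc1cc(OCOC)c([C@H](/C=C/C[C@@H](O[Si](C)(C)C(C)(C)C)CCc2ccccc2)c2ccc(OCOC)cc2)c(OCOC)c1C(=O)/C=C/c1ccccc1 | intermediate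
31 | (2E)-1-{2,4-dihydroxy-3-[(1R,2E,5S)-5-hydroxy-1-(4-hydroxyphenyl)-7-phenylhept-2-en-1-yl]-6-methoxyphenyl}-3-phenylprop-2-en-1-one | COc1cc(O)c([C@H](/C=C/C[C@@H](O)CCc2ccccc2)c2ccc(O)cc2)c(O)c1C(=O)/C=C/c1ccccc1 | target

## Step count and the least certain steps

Total: 17 steps. Longest linear sequence: 13 steps (7 → 8 → 9 → 10 → 11 → 14 → 19 → 20 → 21 → 22 → 26 → 29 → 30 → 31). The side branches are step 1 (partner 2), step 2 (borate 6) and steps 12–13 (olefin 25).

**Step 8 (key step).** The vinylogous-ester stabilisation of 2 raises the barrier of its ring opening. At the temperature then needed, siloxyalkyne 14 may be lost by silyl migration or protonolysis before enough vinylketene 15 is present. The ketene may also oligomerise or acylate the product phenol. The fallback makes the same ketene without a cyclobutenone. Commercial methyl (E)-3-methoxybut-2-enoate is saponified to (E)-3-methoxybut-2-enoic acid F1 and converted with oxalyl chloride into (E)-3-methoxybut-2-enoyl chloride F2. Slow addition of F2 to 14 and Et3N in toluene at room temperature gives 15 by 1,4-dehydrochlorination. It is trapped at once by 14 to give adduct 16, and warming to 80 °C takes 16 on to 19. The fallback sets out from 14 and rejoins the route at 16 and then 19.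

**Step 7.** The likely failure is proton transfer from the activated C3–H of the neutral enyne while base is present, before deprotonation of the alkyne is complete or after silylation. This would erode the configuration at C1 or isomerise the skipped enyne. C-silylation to a silylketene is a smaller risk. The fallback avoids a long-lived acetylide. Alkyne 11 is treated with PhI(OH)OTs to give the alkynyl(phenyl)iodonium tosylate F3. CuOTf (catalytic) converts F3 into (R)-3-[4-(methoxymethoxy)phenyl]pent-4-en-1-yn-1-yl 4-methylbenzenesulfonate F4. MeLi at −78 °C attacks sulfur and releases ynolate 13 directly in the cold, and 13 is silylated as before. This path is longer, and the acidic iodonium step would need buffering for the MOM ether. It sets out from 11 and rejoins at 13 and then 14.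

**Step 14.** The carbene has to form next to a methine carrying two aryl groups, one with two ortho substituents, so turnover may be slow. Slow turnover gives ruthenium hydrides time to move the double bond into conjugation, which destroys C1. The fallback moves the metathesis ahead of protection and iodination, where the olefin is flanked by two small hydroxyl groups. Resorcinol 20 and 25 are coupled with the same second-generation Grubbs catalyst RuCl2(=CHPh)(H2IMes)(PCy3) to give 2-{(1R,2E,5S)-5-[(tert-butyldimethylsilyl)oxy]-1-[4-(methoxymethoxy)phenyl]-7-phenylhept-2-en-1-yl}-5-methoxybenzene-1,3-diol F5. MOMCl and i-Pr2NEt give the bis-MOM ether F6, and NIS iodination of F6 returns 26. The fallback sets out from 20 and rejoins at 26.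

**Step 5.** The acidic fluoride medium may remove the aryl MOM group or the alkynyl silyl group, and facial selectivity with a silyl-substituted alkynyl donor may be lower than wanted. The fallback forms the same bond under basic conditions. Carbinol 9 is isomerised with Ph3SiOReO3 (catalytic) to (E)-3-[4-(methoxymethoxy)phenyl]prop-2-en-1-ol F7, which is converted with diethyl chlorophosphate into the allylic phosphate F8. A copper-catalysed, SN2'-selective enantioselective allylic substitution (CuCl2·2H2O with a chiral sulfonate-bearing N-heterocyclic carbene precursor) with the alkynylaluminium reagent from 3 and i-Bu2AlH gives 10. The fallback sets out from 9 and rejoins at 10.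

**Step 15.** The aryllithium 28 is basic enough to abstract the doubly benzylic, allylic C1–H of a second molecule if the addition is slow. The two ortho substituents may also hold back addition to the aldehyde. The fallback needs no carbanion. Iodide 26 undergoes a carbonylative Suzuki coupling with carbon monoxide and (E)-styrylboronic acid (Pd(OAc)2, di(1-adamantyl)-n-butylphosphine, K2CO3, toluene, 100 °C) to give ketone 30 directly. The fallback sets out from 26 and rejoins at 30, bypassing 29.

**Step 17.** Protic acid may close the 2'-hydroxychalcone to the flavanone by intramolecular oxa-Michael addition, or protonate the electron-rich ring before the last MOM group is gone. The fallback separates the two cleavages and avoids protic acid. Bromotrimethylsilane in CH2Cl2 at −30 °C over 4 Å MS cleaves the three MOM ethers aprotically and gives the C5 silyl ether of the target, F9. HF·pyridine in THF at 0 °C then removes the TBS group. The fallback sets out from 30 and rejoins at 31.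

## Further compounds

F1 | step 8 | (E)-3-methoxybut-2-enoic acid | CO/C(C)=C/C(=O)O
F2 | step 8 | (E)-3-methoxybut-2-enoyl chloride | CO/C(C)=C/C(=O)Cl
F3 | step 7 | {(R)-3-[4-(methoxymethoxy)phenyl]pent-4-en-1-yn-1-yl}(phenyl)iodonium 4-methylbenzenesulfonate | Cc1ccc(cc1)S(=O)(=O)[O-].c1ccccc1[I+]C#C[C@H](C=C)c1ccc(OCOC)cc1
F4 | step 7 | (R)-3-[4-(methoxymethoxy)phenyl]pent-4-en-1-yn-1-yl 4-methylbenzenesulfonate | Cc1ccc(cc1)S(=O)(=O)OC#C[C@H](C=C)c1ccc(OCOC)cc1
F5 | step 14 | 2-{(1R,2E,5S)-5-[(tert-butyldimethylsilyl)oxy]-1-[4-(methoxymethoxy)phenyl]-7-phenylhept-2-en-1-yl}-5-methoxybenzene-1,3-diol | COc1cc(O)c([C@H](/C=C/C[C@@H](O[Si](C)(C)C(C)(C)C)CCc2ccccc2)c2ccc(OCOC)cc2)c(O)c1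
F6 | step 14 | tert-butyl({(3S,5E,7R)-7-[4-methoxy-2,6-bis(methoxymethoxy)phenyl]-7-[4-(methoxymethoxy)phenyl]-1-phenylhept-5-en-3-yl}oxy)dimethylsilane | COc1cc(OCOC)c([C@H](/C=C/C[C@@H](O[Si](C)(C)C(C)(C)C)CCc2ccccc2)c2ccc(OCOC)cc2)c(OCOC)c1
F7 | step 5 | (E)-3-[4-(methoxymethoxy)phenyl]prop-2-en-1-ol | COCOc1ccc(/C=C/CO)cc1
F8 | step 5 | diethyl (E)-3-[4-(methoxymethoxy)phenyl]prop-2-en-1-yl phosphate | CCOP(=O)(OCC)OC/C=C/c1ccc(OCOC)cc1
F0 | step 15 | none | none
F9 | step 17 | (2E)-1-{3-[(1R,2E,5S)-5-[(tert-butyldimethylsilyl)oxy]-1-(4-hydroxyphenyl)-7-phenylhept-2-en-1-yl]-2,4-dihydroxy-6-methoxyphenyl}-3-phenylprop-2-en-1-one | COc1cc(O)c([C@H](/C=C/C[C@@H](O[Si](C)(C)C(C)(C)C)CCc2ccccc2)c2ccc(O)cc2)c(O)c1C(=O)/C=C/c1ccccc1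
A1 | alternative 1 | ring A iodide with the protected side chain (constitution of 26) | COc1cc(OCOC)c([C@H](/C=C/C[C@@H](O[Si](C)(C)C(C)(C)C)CCc2ccccc2)c2ccc(OCOC)cc2)c(OCOC)c1I
A2 | alternative 1 | (E)-styrylboronic acid | OB(O)/C=C/c1ccccc1
A3 | alternative 1 | carbon monoxide | [C-]#[O+]
A4 | alternative 1 | fully protected target (constitution of 30) | COc1cc(OCOC)c([C@H](/C=C/C[C@@H](O[Si](C)(C)C(C)(C)C)CCc2ccccc2)c2ccc(OCOC)cc2)c(OCOC)c1C(=O)/C=C/c1ccccc1
A5 | alternative 2 | (8E)-4-{(1S,2E,5S)-5-[(tert-butyldimethylsilyl)oxy]-1-[4-(methoxymethoxy)phenyl]-7-phenylhept-2-en-1-yl}-1,1-dimethoxy-9-phenylnona-1,8-diene-3,5,7-trione | COC(OC)=CC(=O)C([C@H](/C=C/C[C@@H](O[Si](C)(C)C(C)(C)C)CCc2ccccc2)c2ccc(OCOC)cc2)C(=O)CC(=O)/C=C/c1ccccc1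
A6 | alternative 2 | target protected as ring B MOM ether and C5 silyl ether | COc1cc(O)c([C@H](/C=C/C[C@@H](O[Si](C)(C)C(C)(C)C)CCc2ccccc2)c2ccc(OCOC)cc2)c(O)c1C(=O)/C=C/c1ccccc1
A7 | alternative 3 | 2-{(1R,2E)-3-bromo-1-[4-(methoxymethoxy)phenyl]prop-2-en-1-yl}-5-methoxy-1,3-bis(methoxymethoxy)benzene | COc1cc(OCOC)c([C@H](/C=C/Br)c2ccc(OCOC)cc2)c(OCOC)c1
A8 | alternative 3 | vinylboronic acid pinacol ester | C=CB1OC(C)(C)C(C)(C)O1
A9 | alternative 3 | phenethyllithium | [Li]CCc1ccccc1
A10 | alternative 3 | C5 pinacol boronate of the protected 2-(diarylheptenyl)-5-methoxyresorcinol | COc1cc(OCOC)c([C@H](/C=C/C[C@@H](B2OC(C)(C)C(C)(C)O2)CCc2ccccc2)c2ccc(OCOC)cc2)c(OCOC)c1
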